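**Retrosynthetic overview**

- Feature: in the chromenone (O1, C2 with the chain, C4=O, C4a, C5 carbinol, C6–C8, C8a) the carbocycle is the pyranone bond C4a=C8a bridged by the four carbons C5–C8, with oxygen on C5 next to C4a. This is a 1-hydroxycyclobutyl group on C4a, opened at one ring bond and re-closed on C8a.
- Target 19 ⇒ dione 18 by enantioselective reduction of the C5 ketone (the only stereocentre, set last).
- 18 ⇒ cyclobutanol 17 by disconnecting C8–C8a: oxidative radical ring expansion of the cyclobutanol onto the free C6–H of the pyranone (carbocycle formed second).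
- 17 ⇒ dioxinone 13 + enamine 8: an acylketene/enamine annulation builds the pyranone ring first, with the chain at C2 and the silyl-protected cyclobutanol at C5.
- 13 ⇒ dioxinone 11 + iodide 10 (from the Z-C16 alcohol 9); 8 ⇒ cyclobutanone 1, allylmagnesium bromide 2 and morpholine 7.

Key step: step 9

Assumption: commercial (Z)-hexadec-11-en-1-ol is taken as geometrically pure and its alkene is untouched up to the target; the open-shell species of step 9 are transient radicals and carry no compound numbers.

**Route**

Step 1
Reactants: 1 cyclobutanone; 2 allylmagnesium bromide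
Product: 3 1-(prop-2-en-1-yl)cyclobutan-1-ol
Conditions: Et2O, 0 °C to rt; aq NH4Cl
Reagents that add atoms: none
Why: Grignard 1,2-addition to an unhindered, strained ketone should be fast because it relieves angle strain at the carbonyl carbon; no stereocentre arises.

Step 2
Reactants: 3 1-(prop-2-en-1-yl)cyclobutan-1-ol
Product: 4 triethyl{[1-(prop-2-en-1-yl)cyclobutyl]oxy}silane
Conditions: Et3SiOTf, 2,6-lutidine, CH2Cl2, –78 to 0 °C
Reagents that add atoms: triethylsilyl trifluoromethanesulfonate, CC[Si](CC)(CC)OS(=O)(=O)C(F)(F)F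
Why: Silyl triflate silylation reaches tertiary alcohols, and the ether prevents retro-aldol or dehydration of the later β-oxy aldehyde and keeps the hydroxyl from trapping the acylketene.

Step 3
Reactants: 4 triethyl{[1-(prop-2-en-1-yl)cyclobutyl]oxy}silane
Product: 6 2-[1-(triethylsilyloxy)cyclobutyl]acetaldehyde, via secondary ozonide 5 (not isolated)
Conditions: O3, CH2Cl2, –78 °C; then PPh3, –78 °C to rt
Reagents that add atoms: ozone, [O-][O+]=O
Why: Ozonolysis of the only alkene with reductive work-up should give the aldehyde under neutral conditions that a triethylsilyl ether tolerates.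

Step 4
Reactants: 6 2-[1-(triethylsilyloxy)cyclobutyl]acetaldehyde; 7 morpholine
Product: 8 4-{(E)-2-[1-(triethylsilyloxy)cyclobutyl]ethenyl}morpholine
Conditions: 7 (1.1 equiv), 4 Å molecular sieves, PhMe, 0 °C to rt; filtered, concentrated under high vacuum, used crude
Reagents that add atoms: none
Why: Enamine condensation of an α-unbranched aldehyde with a secondary amine under acid-free dehydration should give the E enamine, the quaternary β-substituent enforcing the trans geometry.

Step 5
Reactants: 9 (Z)-hexadec-11-en-1-ol
Product: 10 (Z)-16-iodohexadec-5-ene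
Conditions: I2, PPh3, imidazole, CH2Cl2, 0 °C to rt
Reagents that add atoms: iodine, II
Why: Appel-type iodination proceeds by SN2 displacement of the alkoxyphosphonium at a primary carbon and leaves the remote Z alkene alone.

Step 6
Reactants: 11 2,2,6-trimethyl-4H-1,3-dioxin-4-one; 10 (Z)-16-iodohexadec-5-ene
Product: 13 6-[(12Z)-heptadec-12-en-1-yl]-2,2-dimethyl-4H-1,3-dioxin-4-one, via lithium dienolate 12 (not isolated)
Conditions: LiN(iPr)2, THF, –78 °C; DMPU; then 10, –78 to –20 °C
Reagents that add atoms: none
Why: Vinylogous (γ) alkylation of the dioxinone dienolate with a primary iodide in the presence of a polar cosolvent extends the 6-methyl group by sixteen carbons, which places the alkene at C12 of the new chain.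

Step 7
Reactants: 13 6-[(12Z)-heptadec-12-en-1-yl]-2,2-dimethyl-4H-1,3-dioxin-4-one; 8 4-{(E)-2-[1-(triethylsilyloxy)cyclobutyl]ethenyl}morpholine
Product: 16 2-[(12Z)-heptadec-12-en-1-yl]-5-[1-(triethylsilyloxy)cyclobutyl]-4H-pyran-4-one, via acylketene 14 (not isolated), via morpholine aminal 15 (not isolated)
Conditions: 8 (1.5 equiv), PhMe, 110 °C; then AcOH, rt
Reagents that add atoms: none
Why: Thermal retro-hetero-Diels–Alder of the dioxinone releases acylketene 14, the enamine β-carbon attacks the ketene carbon while the acyl oxygen closes on the iminium carbon (formal hetero-Diels–Alder, an established way from dioxinones and enamines to 4-pyranones), and acid-assisted E1cB loss of morpholine from 15 leaves the chain at C2, the cyclobutyl carbon at C5 and hydrogen at C6.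

Step 8
Reactants: 16 2-[(12Z)-heptadec-12-en-1-yl]-5-[1-(triethylsilyloxy)cyclobutyl]-4H-pyran-4-one
Product: 17 2-[(12Z)-heptadec-12-en-1-yl]-5-(1-hydroxycyclobutyl)-4H-pyran-4-one
Conditions: Bu4NF, AcOH, THF, 0 °C to rt
Reagents that add atoms: none
Why: Fluoride-mediated desilylation is driven by the Si–F bond, and the acetic acid buffer keeps the medium near neutral so that neither the electrophilic pyranone nor the tertiary carbinol is attacked.

Step 9
Reactants: 17 2-[(12Z)-heptadec-12-en-1-yl]-5-(1-hydroxycyclobutyl)-4H-pyran-4-one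
Product: 18 2-[(12Z)-heptadec-12-en-1-yl]-7,8-dihydro-6H-chromene-4,5-dione
Conditions: AgNO3 (20 mol %), K2S2O8 (3 equiv), CH2Cl2/H2O 1:1, 30 °C, dark, N2
Reagents that add atoms: none
Why: Proposed new method: monovalent silver forms the silver cyclobutanolate of 17, which persulfate (through divalent silver) oxidises to the cyclobutyloxy radical; strain-driven β-scission of either of the two equivalent ring bonds gives the C5 ketone and a primary C8 radical. This nucleophilic alkyl radical adds to C8a (pyranone C6) in a 6-endo-trig closure that forms C8–C8a and the carbocycle, and the resulting C4a radical, flanked by the C4 and C5 carbonyls, loses one electron and the C8a proton to restore the pyranone. The closest known reaction is the AgNO3/K2S2O8 ring expansion of 1-arylcyclobutanols to 1-tetralones, where the same γ-keto radical closes on an arene ortho carbon; here the acceptor is the unsubstituted β-carbon of a doubly activated enol-ether alkene, which should be at least as good a radical trap. The step needs attack at C8a and not at C4a (5-exo, spiro): polarity matching with the electron-poor β-carbon, the doubly stabilised radical that results, and the sp2 C5 carbonyl inside the tether, which strains the 5-exo transition state, all favour the six-membered ring. No stereocentre is formed, and the remote Z alkene should survive because ring opening and cyclisation are fast and intramolecular while the oxidant stays in the aqueous phase.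

Step 10
Reactants: 18 2-[(12Z)-heptadec-12-en-1-yl]-7,8-dihydro-6H-chromene-4,5-dione
Product: 19 (5S)-2-[(12Z)-heptadec-12-en-1-yl]-5-hydroxy-5,6,7,8-tetrahydro-4H-chromen-4-one
Conditions: RuCl(p-cymene)[(S,S)-TsDPEN] (2 mol %), HCO2H/Et3N 5:2, CH2Cl2, 30 °C
Reagents that add atoms: none
Why: Noyori–Ikariya asymmetric transfer hydrogenation should reduce only the C5 ketone (the pyranone carbonyl and the isolated alkene are inert); by analogy with 1-tetralone, the (S,S) catalyst places the sp2 C4a side next to the η6-arene and delivers hydride to the Re face of C5, giving the S alcohol irreversibly as CO2 is lost.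

**Compound list**

1 | cyclobutanone | O=C1CCC1 | starting material
2 | allylmagnesium bromide | C=CC[Mg]Br | starting material
3 | 1-(prop-2-en-1-yl)cyclobutan-1-ol | C=CCC1(O)CCC1 | intermediate
4 | triethyl{[1-(prop-2-en-1-yl)cyclobutyl]oxy}silane | C=CCC1(O[Si](CC)(CC)CC)CCC1 | intermediate
5 | 3-{[1-(triethylsilyloxy)cyclobutyl]methyl}-1,2,4-trioxolane (secondary ozonide, racemic) | CC[Si](CC)(CC)OC1(CC2OCOO2)CCC1 | intermediate
6 | 2-[1-(triethylsilyloxy)cyclobutyl]acetaldehyde | CC[Si](CC)(CC)OC1(CC=O)CCC1 | intermediate
7 | morpholine | C1COCCN1 | starting material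
8 | 4-{(E)-2-[1-(triethylsilyloxy)cyclobutyl]ethenyl}morpholine | CC[Si](CC)(CC)OC1(/C=C/N2CCOCC2)CCC1 | intermediate
9 | (Z)-hexadec-11-en-1-ol | CCCC/C=C\CCCCCCCCCCO | starting material
10 | (Z)-16-iodohexadec-5-ene [(Z)-hexadec-11-enyl iodide] | CCCC/C=C\CCCCCCCCCCI | intermediate
11 | 2,2,6-trimethyl-4H-1,3-dioxin-4-one | CC1=CC(=O)OC(C)(C)O1 | starting material
12 | lithium 2,2-dimethyl-6-methylidene-6H-1,3-dioxin-4-olate (lithium dienolate of 11) | [Li+].C=C1C=C([O-])OC(C)(C)O1 | intermediate
13 | 6-[(12Z)-heptadec-12-en-1-yl]-2,2-dimethyl-4H-1,3-dioxin-4-one | CCCC/C=C\CCCCCCCCCCCC1=CC(=O)OC(C)(C)O1 | intermediate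
14 | (15Z)-3-oxoicosa-1,15-dien-1-one (acylketene) | CCCC/C=C\CCCCCCCCCCCC(=O)C=C=O | intermediate
15 | 6-[(12Z)-heptadec-12-en-1-yl]-2-(morpholin-4-yl)-3-[1-(triethylsilyloxy)cyclobutyl]-2,3-dihydro-4H-pyran-4-one (racemic, relative configuration not defined) | CCCC/C=C\CCCCCCCCCCCC1=CC(=O)C(C2(O[Si](CC)(CC)CC)CCC2)C(N2CCOCC2)O1 | intermediate
16 | 2-[(12Z)-heptadec-12-en-1-yl]-5-[1-(triethylsilyloxy)cyclobutyl]-4H-pyran-4-one | CCCC/C=C\CCCCCCCCCCCc1cc(=O)c(C2(O[Si](CC)(CC)CC)CCC2)co1 | intermediate
17 | 2-[(12Z)-heptadec-12-en-1-yl]-5-(1-hydroxycyclobutyl)-4H-pyran-4-one | CCCC/C=C\CCCCCCCCCCCc1cc(=O)c(C2(O)CCC2)co1 | intermediate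
18 | 2-[(12Z)-heptadec-12-en-1-yl]-7,8-dihydro-6H-chromene-4,5-dione | CCCC/C=C\CCCCCCCCCCCc1cc(=O)c2c(o1)CCCC2=O | intermediate
19 | (5S)-2-[(12Z)-heptadec-12-en-1-yl]-5-hydroxy-5,6,7,8-tetrahydro-4H-chromen-4-one | CCCC/C=C\CCCCCCCCCCCc1cc(=O)c2c(o1)CCC[C@@H]2O | target

**Step count**

Total step count: 10
Longest linear sequence: 8 steps (steps 1, 2, 3, 4, 7, 8, 9, 10 from cyclobutanone)

**Steps most likely to fail**

1. Step 9 (key step). The ring-opened γ-keto radical may be oxidised or quenched before it closes, may close 5-exo at C4a, or the sulfate radical anion may attack or isomerise the chain alkene. The fallback uses known chemistry, sets out from 13 and comes back to the route at 18. Heating 13 with cyclohexane-1,3-dione in toluene at 110 °C regenerates acylketene 14, which acylates the enol oxygen to give 3-oxocyclohex-1-en-1-yl (15Z)-3-oxoicos-15-enoate F1. Et3N with catalytic DMAP in MeCN at rt induces the O-to-C acyl shift typical of 1,3-dione enol esters and gives 3-hydroxy-2-[(15Z)-3-oxoicos-15-enoyl]cyclohex-2-en-1-one F2. Trifluoroacetic acid in CH2Cl2 then cyclodehydrates F2 to the fused 4-pyranone 18, which continues with step 10.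

2. Step 7. The allylic silyloxy group may ionise under push from the enamine nitrogen in hot toluene, and morpholine set free early may capture the acylketene in place of the hindered enamine carbon. The fallback sets out from 13 and 1 and comes back at 17, so that steps 1–4 and 8 are bypassed.
   - Heating 13 with excess butyl vinyl ether in toluene at 110 °C (sealed) traps acylketene 14 as racemic 2-butoxy-6-[(12Z)-heptadec-12-en-1-yl]-2,3-dihydro-4H-pyran-4-one F3, the usual hetero-Diels–Alder adduct of acylketenes with vinyl ethers.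
   - Kinetic deprotonation at C3 with LiN(iPr)2 in THF at –78 °C and aldol addition to cyclobutanone 1, quenched cold with AcOH, should give 2-butoxy-6-[(12Z)-heptadec-12-en-1-yl]-3-(1-hydroxycyclobutyl)-2,3-dihydro-4H-pyran-4-one F4. The enolate has a β-alkoxy leaving group, so it must be kept cold and trapped quickly.
   - Catalytic p-TsOH in CH2Cl2 at rt eliminates butanol across C2–C3 and aromatises F4 to 17.

3. Step 10. Hydride transfer to a carbonyl that is part of a vinylogous ester may be slow, and the neighbouring C4 carbonyl may erode facial discrimination. The fallback replaces asymmetric reduction by resolution, sets out from 18 and comes back at 19. Luche reduction (NaBH4, CeCl3·7H2O, MeOH, –40 °C) should give racemic 2-[(12Z)-heptadec-12-en-1-yl]-5-hydroxy-5,6,7,8-tetrahydro-4H-chromen-4-one F5, the pyranone carbonyl being inert. Novozym 435 (immobilised Candida antarctica lipase B) with vinyl acetate in MTBE at 30 °C should then acetylate the R enantiomer (Kazlauskas rule: fused sp2 side large, CH2 side medium) to (5R)-2-[(12Z)-heptadec-12-en-1-yl]-4-oxo-5,6,7,8-tetrahydro-4H-chromen-5-yl acetate F6. The unreacted S alcohol is 19, at most half of the material, and is separated by chromatography.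

Further compounds
F1 | step 9 | 3-oxocyclohex-1-en-1-yl (15Z)-3-oxoicos-15-enoate | CCCC/C=C\CCCCCCCCCCCC(=O)CC(=O)OC1=CC(=O)CCC1
F2 | step 9 | 3-hydroxy-2-[(15Z)-3-oxoicos-15-enoyl]cyclohex-2-en-1-one | CCCC/C=C\CCCCCCCCCCCC(=O)CC(=O)C1=C(O)CCCC1=O
F3 | step 7 | 2-butoxy-6-[(12Z)-heptadec-12-en-1-yl]-2,3-dihydro-4H-pyran-4-one (racemic) | CCCC/C=C\CCCCCCCCCCCC1=CC(=O)CC(OCCCC)O1
F4 | step 7 | 2-butoxy-6-[(12Z)-heptadec-12-en-1-yl]-3-(1-hydroxycyclobutyl)-2,3-dihydro-4H-pyran-4-one (racemic, relative configuration not defined) | CCCC/C=C\CCCCCCCCCCCC1=CC(=O)C(C2(O)CCC2)C(OCCCC)O1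
F5 | step 10 | 2-[(12Z)-heptadec-12-en-1-yl]-5-hydroxy-5,6,7,8-tetrahydro-4H-chromen-4-one (racemic) | CCCC/C=C\CCCCCCCCCCCc1cc(=O)c2c(o1)CCCC2O
F6 | step 10 | (5R)-2-[(12Z)-heptadec-12-en-1-yl]-4-oxo-5,6,7,8-tetrahydro-4H-chromen-5-yl acetate | CCCC/C=C\CCCCCCCCCCCc1cc(=O)c2c(o1)CCC[C@H]2OC(C)=O
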